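**Strategy.** Everything rests on cutting the ring bond C3–C4 of the epoxycyclohexenol core (C1–C6). The carbinol C3 stands next to C4, the α-carbon of the acrylate-type unit C5=C4–CH2OH (carried as the ester), which is a Morita–Baylis–Hillman retron inside the six-membered ring. A phosphine-mediated cyclisation of an acyclic cis-epoxy aldehyde enoate, with C1, C2 and C6 already set and C1′ masked as CH2OPMB, forms C3–C4, closes the carbocycle, creates C3 and restores C4=C5 in one operation. The side chain is then grown from C1′: addition of a (Z)-2-stannylpropenyl unit, iododestannylation and Suzuki coupling with a terpenoid vinylboronate obtained by Ti(III)-mediated epoxy-olefin cyclisation.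

Key step: step 10

Assumption: (E)-geranyl acetate, propyne, hexamethylditin, the D-fructose-derived Shi ketone and 2-(dichloromethyl)pinacolborane are bought; C1–C6 (C1, C2 = oxirane carbons) and C1′–C5′ denote core and side-chain carbons of the target, and the core descriptors in the names of 17–21, 25, 26 and 34 use this numbering (PMB = 4-methoxybenzyl, TES = triethylsilyl, TBS = tert-butyldimethylsilyl).

**Core: butynediol to the C1′ aldehyde**

Step 1
Reactants: 1 but-2-yne-1,4-diol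
Product: 2 4-[(4-methoxybenzyl)oxy]but-2-yn-1-ol
Conditions: NaH (1 equiv), PMBCl (1 equiv), diol in excess (3 equiv), THF/DMF, 0 °C to rt
Reagents that add atoms: 4-methoxybenzyl chloride COc1ccc(CCl)cc1
Why: Williamson etherification of a symmetrical diol used in excess, so that statistical mono-alkylation should dominate over the bis-ether.

Step 2
Reactants: 2 4-[(4-methoxybenzyl)oxy]but-2-yn-1-ol
Product: 4 (2Z)-3-iodo-4-[(4-methoxybenzyl)oxy]but-2-en-1-ol, via cyclic sodium alkenylaluminate 3 (not isolated)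
Conditions: Red-Al, THF, 0 °C to rt; then I2, THF, −78 °C
Reagents that add atoms: iodine II
Why: Hydroxyl-directed trans-hydroalumination of the propargylic alcohol places aluminium on the distal alkyne carbon in a five-membered alkoxyaluminate, and iodinolysis with retention gives the (Z)-γ-iodoallylic alcohol (Corey-type hydroalumination–iodination).

Step 3
Reactants: 4 (2Z)-3-iodo-4-[(4-methoxybenzyl)oxy]but-2-en-1-ol; 5 acrolein
Product: 7 rac-(4Z)-4-{[(4-methoxybenzyl)oxy]methyl}hexa-1,4-diene-3,6-diol, via dilithio alkoxide-alkenyllithium 6 (not isolated)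
Conditions: MeLi (1.05 equiv), Et2O, −78 °C; t-BuLi (2.1 equiv), −78 °C; acrolein, −78 °C; NH4Cl
Reagents that add atoms: none
Why: After O-deprotonation, iodine–lithium exchange proceeds with retention to a (Z)-alkenyllithium that carries no silyl group able to migrate to carbon, and its 1,2-addition to acrolein forms the C1–C6 bond with the C3 and C6 arms cis on the alkene.

Step 4
Reactants: 7 rac-(4Z)-4-{[(4-methoxybenzyl)oxy]methyl}hexa-1,4-diene-3,6-diol
Product: 8 rac-(4Z)-4-{[(4-methoxybenzyl)oxy]methyl}-6-[(triethylsilyl)oxy]hexa-1,4-dien-3-ol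
Conditions: TESCl (1.05 equiv), imidazole, CH2Cl2, −78 to −40 °C
Reagents that add atoms: chlorotriethylsilane CC[Si](Cl)(CC)CC
Why: Silylation should be selective for the primary hydroxyl over the hindered bis-allylic secondary one.

Step 5
Reactants: 8 rac-(4Z)-4-{[(4-methoxybenzyl)oxy]methyl}-6-[(triethylsilyl)oxy]hexa-1,4-dien-3-ol
Product: 9 (3S,4Z)-4-{[(4-methoxybenzyl)oxy]methyl}-6-[(triethylsilyl)oxy]hexa-1,4-dien-3-ol
Conditions: immobilised lipase (Amano PS or CAL-B), vinyl acetate, MTBE, 30 °C, stopped just past half conversion; chromatography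
Reagents that add atoms: none
Why: Lipase-catalysed kinetic resolution by transesterification; by Kazlauskas' rule (vinyl as medium group, trisubstituted alkenyl as large group) the (R)-alcohol should be acetylated and the (S)-alcohol, which has the C6 configuration of the target, recovered.

Step 6
Reactants: 9 (3S,4Z)-4-{[(4-methoxybenzyl)oxy]methyl}-6-[(triethylsilyl)oxy]hexa-1,4-dien-3-ol; 10 methyl acrylate
Product: 11 methyl (2E,4S,5Z)-4-hydroxy-5-{[(4-methoxybenzyl)oxy]methyl}-7-[(triethylsilyl)oxy]hepta-2,5-dienoate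
Conditions: Hoveyda–Grubbs II (5 mol%), methyl acrylate (5 equiv), CH2Cl2, 40 °C
Reagents that add atoms: none
Why: Olefin cross-metathesis of the terminal vinyl carbinol with the electron-poor acrylate should give the (E)-γ-hydroxy enoate, the trisubstituted alkene being too hindered to take part.

Step 7
Reactants: 11 methyl (2E,4S,5Z)-4-hydroxy-5-{[(4-methoxybenzyl)oxy]methyl}-7-[(triethylsilyl)oxy]hepta-2,5-dienoate
Product: 12 methyl (2E,4S)-4-hydroxy-4-[(2R,3S)-2-{[(4-methoxybenzyl)oxy]methyl}-3-{[(triethylsilyl)oxy]methyl}oxiran-2-yl]but-2-enoate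
Conditions: mCPBA, NaHCO3, CH2Cl2, 0 °C to rt
Reagents that add atoms: 3-chloroperbenzoic acid OOC(=O)c1cccc(Cl)c1
Why: Hydroxyl-directed (Henbest) peracid epoxidation of the only electron-rich alkene; A(1,3) strain with the cis CH2OTES arm holds the C6–H in the alkene plane, so the hydrogen-bonded peracid should deliver oxygen syn to the C6 hydroxyl and set C1 and C2 in the threo sense.

Step 8
Reactants: 12 methyl (2E,4S)-4-hydroxy-4-[(2R,3S)-2-{[(4-methoxybenzyl)oxy]methyl}-3-{[(triethylsilyl)oxy]methyl}oxiran-2-yl]but-2-enoate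
Product: 13 methyl (2E,4S)-4-[(tert-butyldimethylsilyl)oxy]-4-[(2S,3S)-2-{[(4-methoxybenzyl)oxy]methyl}-3-{[(triethylsilyl)oxy]methyl}oxiran-2-yl]but-2-enoate
Conditions: TBSOTf, 2,6-lutidine, CH2Cl2, −78 °C
Reagents that add atoms: tert-butyldimethylsilyl triflate CC(C)(C)[Si](C)(C)OS(=O)(=O)C(F)(F)F
Why: Silyl triflate/lutidine silylation of the hindered secondary carbinol at low temperature, under which oxirane, TES ether and enoate should be untouched.

Step 9
Reactants: 13 methyl (2E,4S)-4-[(tert-butyldimethylsilyl)oxy]-4-[(2S,3S)-2-{[(4-methoxybenzyl)oxy]methyl}-3-{[(triethylsilyl)oxy]methyl}oxiran-2-yl]but-2-enoate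
Product: 14 methyl (2E,4S)-4-[(tert-butyldimethylsilyl)oxy]-4-[(2S,3R)-3-formyl-2-{[(4-methoxybenzyl)oxy]methyl}oxiran-2-yl]but-2-enoate
Conditions: (COCl)2, DMSO, CH2Cl2, −78 to −40 °C; Et3N, −78 to 0 °C
Reagents that add atoms: none
Why: Swern oxidative desilylation: the chlorosulfonium salt cleaves the primary TES ether and oxidises it in the same pot while the secondary TBS ether survives, and the oxirane C2–H, though α to the aldehyde, cannot enolise without forming an alkylidene oxirane, so the cis-epoxy aldehyde keeps its configuration.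

Step 10
Reactants: 14 methyl (2E,4S)-4-[(tert-butyldimethylsilyl)oxy]-4-[(2S,3R)-3-formyl-2-{[(4-methoxybenzyl)oxy]methyl}oxiran-2-yl]but-2-enoate
Product: 17 methyl (1S,2S,3R,6S)-6-[(TBS)oxy]-1,2-epoxy-3-hydroxy-1-{[(4-methoxybenzyl)oxy]methyl}cyclohex-4-ene-4-carboxylate, via C5-phosphonium ester enolate zwitterion 15 (not isolated), via cyclised phosphonium alkoxide 16 (not isolated)
Conditions: PMe3 (1.0 equiv, 1 M in THF), tert-amyl alcohol, rt, degassed
Reagents that add atoms: none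
Why: Trimethylphosphine adds reversibly to C5 of the enoate to give the phosphonium enolate 15, whose C4 attacks the C3 aldehyde to give alkoxide 16, and proton transfer followed by E1cB loss of the phosphine restores C4=C5 inside the new ring. The closest known reaction type is the trialkylphosphine-mediated intramolecular Morita–Baylis–Hillman cyclisation of ω-formyl enoates and thioenoates to 6-hydroxycyclohex-1-ene carboxylates. The ring closes in the 6-(enolexo)-exo-trig mode, and the cis-oxirane holds the aldehyde and enoate arms on one side so that no other ring size is within reach. The new stereocentre C3 is controlled by the oxirane: in the half-chair transition state the C=O points away from the C2–O bond (dipole-opposed), so the hydroxyl should end trans to the oxirane. The step needs the phosphine to attack C5 in preference to the oxirane or the aldehyde, and no β-elimination at C6; the small soft phosphine, the non-enolisable aldehyde and the poor silyloxide leaving group secure this. The protic solvent protonates the C3 alkoxide before it can undergo Payne rearrangement.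

Step 11
Reactants: 17 methyl (1S,2S,3R,6S)-6-[(TBS)oxy]-1,2-epoxy-3-hydroxy-1-{[(4-methoxybenzyl)oxy]methyl}cyclohex-4-ene-4-carboxylate
Product: 18 (1S,2S,3R,6S)-6-[(TBS)oxy]-1,2-epoxy-4-(hydroxymethyl)-1-{[(4-methoxybenzyl)oxy]methyl}cyclohex-4-en-3-ol
Conditions: DIBAL-H (3.5 equiv), CH2Cl2, −78 °C; Rochelle salt
Reagents that add atoms: none
Why: DIBAL-H 1,2-reduction of the enoate to the allylic alcohol at −78 °C, where oxirane, silyl and PMB ethers should be inert.

Step 12
Reactants: 18 (1S,2S,3R,6S)-6-[(TBS)oxy]-1,2-epoxy-4-(hydroxymethyl)-1-{[(4-methoxybenzyl)oxy]methyl}cyclohex-4-en-3-ol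
Product: 19 (1S,2S,3R,6S)-3,6-bis[(TBS)oxy]-4-{[(TBS)oxy]methyl}-1,2-epoxy-1-{[(4-methoxybenzyl)oxy]methyl}cyclohex-4-ene
Conditions: TBSOTf (2.5 equiv), 2,6-lutidine, CH2Cl2, −78 to 0 °C
Reagents that add atoms: tert-butyldimethylsilyl triflate CC(C)(C)[Si](C)(C)OS(=O)(=O)C(F)(F)F
Why: Exhaustive silylation of the primary allylic and the C3 hydroxyl; the C3 silyl ether later screens one flank of the C1′ aldehyde.

Step 13
Reactants: 19 (1S,2S,3R,6S)-3,6-bis[(TBS)oxy]-4-{[(TBS)oxy]methyl}-1,2-epoxy-1-{[(4-methoxybenzyl)oxy]methyl}cyclohex-4-ene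
Product: 20 [(1S,2S,3R,6S)-3,6-bis[(TBS)oxy]-4-{[(TBS)oxy]methyl}-1,2-epoxycyclohex-4-en-1-yl]methanol
Conditions: DDQ, CH2Cl2/pH 7 buffer, 0 °C
Reagents that add atoms: none
Why: Oxidative PMB cleavage by DDQ (benzylic hydride abstraction, then hydrolysis of the oxocarbenium ion), which should leave silyl ethers, oxirane and the electron-poor ring alkene alone.

Step 14
Reactants: 20 [(1S,2S,3R,6S)-3,6-bis[(TBS)oxy]-4-{[(TBS)oxy]methyl}-1,2-epoxycyclohex-4-en-1-yl]methanol
Product: 21 (1S,2S,3R,6S)-3,6-bis[(TBS)oxy]-4-{[(TBS)oxy]methyl}-1,2-epoxycyclohex-4-ene-1-carbaldehyde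
Conditions: Dess–Martin periodinane, NaHCO3, CH2Cl2, 0 °C to rt
Reagents that add atoms: none
Why: Dess–Martin oxidation of the neopentyl-type primary alcohol under buffered conditions; the aldehyde sits on the quaternary C1 and has no α-hydrogen.

**C2′–C3′ unit and its attachment**

Step 15
Reactants: 22 propyne
Product: 23 (1Z)-1,2-bis(trimethylstannyl)prop-1-ene
Conditions: Me3SnSnMe3, Pd(PPh3)4 (2 mol%), THF, 65 °C, sealed tube
Reagents that add atoms: hexamethylditin C[Sn](C)(C)[Sn](C)(C)C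
Why: Pd(0)-catalysed syn-distannylation of a terminal alkyne gives the cis-1,2-distannylalkene.

Step 16
Reactants: 21 (1S,2S,3R,6S)-3,6-bis[(TBS)oxy]-4-{[(TBS)oxy]methyl}-1,2-epoxycyclohex-4-ene-1-carbaldehyde; 23 (1Z)-1,2-bis(trimethylstannyl)prop-1-ene
Product: 25 (1S,2Z)-1-[(1S,2S,3R,6S)-3,6-bis[(TBS)oxy]-4-{[(TBS)oxy]methyl}-1,2-epoxycyclohex-4-en-1-yl]-3-(trimethylstannyl)but-2-en-1-ol, via (Z)-2-(trimethylstannyl)prop-1-enyllithium 24 (not isolated)
Conditions: 23, MeLi (1.0 equiv), THF, −78 °C; then 21, THF, −78 °C; NH4Cl at −78 °C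
Reagents that add atoms: none
Why: Tin–lithium exchange takes the less hindered terminal stannyl group with retention, and the alkenyllithium adds to the aldehyde in THF without chelation; Felkin–Anh/Cornforth attack anti to the C1–O oxirane bond along the C6–H flank, the C2 flank being screened by the syn C3 silyl ether, should set C1′ as S.

Step 17
Reactants: 25 (1S,2Z)-1-[(1S,2S,3R,6S)-3,6-bis[(TBS)oxy]-4-{[(TBS)oxy]methyl}-1,2-epoxycyclohex-4-en-1-yl]-3-(trimethylstannyl)but-2-en-1-ol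
Product: 26 (1S,2Z)-1-[(1S,2S,3R,6S)-3,6-bis[(TBS)oxy]-4-{[(TBS)oxy]methyl}-1,2-epoxycyclohex-4-en-1-yl]-3-iodobut-2-en-1-ol
Conditions: I2 (1.05 equiv), CH2Cl2, 0 °C
Reagents that add atoms: iodine II
Why: Ipso-iododestannylation with retention of alkene geometry; the C–Sn bond reacts far faster than the ring alkene or the hydroxyl.

**Terpenoid half**

Step 18
Reactants: 27 (E)-geranyl acetate
Product: 28 (2E)-5-[(2R)-3,3-dimethyloxiran-2-yl]-3-methylpent-2-en-1-yl acetate
Conditions: D-fructose-derived Shi ketone (30 mol%), Oxone, K2CO3, Bu4NHSO4, MeCN/dimethoxymethane/aqueous buffer, 0 °C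
Reagents that add atoms: potassium peroxymonosulfate [K+].[O-]S(=O)(=O)OO
Why: Shi epoxidation: the chiral dioxirane attacks the electron-rich 6,7-alkene (the 2,3-alkene is deactivated by the allylic acetate) through the spiro transition state, which should give the (R)-oxirane.

Step 19
Reactants: 28 (2E)-5-[(2R)-3,3-dimethyloxiran-2-yl]-3-methylpent-2-en-1-yl acetate
Product: 29 [(1S,3R)-3-hydroxy-2,2-dimethyl-6-methylidenecyclohexyl]methyl acetate
Conditions: Cp2TiCl2 (2.2 equiv), Mn dust, THF, rt; dilute aqueous acid work-up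
Reagents that add atoms: none
Why: Titanocene(III) opens the oxirane homolytically to the tertiary β-titanoxy radical, which closes 6-endo through a chair with titanoxy and acetoxymethyl groups equatorial (setting the ring CH cis to the hydroxyl), and the tertiary radical is trapped by Ti(III) and released as the exocyclic alkene (Nugent–RajanBabu-type radical cyclisation).

Step 20
Reactants: 29 [(1S,3R)-3-hydroxy-2,2-dimethyl-6-methylidenecyclohexyl]methyl acetate
Product: 30 [(3R,4S,6R)-6-hydroxy-5,5-dimethyl-1-oxaspiro[2.5]octan-4-yl]methyl acetate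
Conditions: mCPBA, NaHCO3, CH2Cl2, 0 °C
Reagents that add atoms: 3-chloroperbenzoic acid OOC(=O)c1cccc(Cl)c1
Why: Peracid epoxidation of the exocyclic alkene should occur on the equatorial face, the axial face being screened by the syn-axial methyl of the gem-dimethyl carbon (as in epoxidations of 8(12)-drimenes), which places the spiro oxygen trans to the acetoxymethyl group.

Step 21
Reactants: 30 [(3R,4S,6R)-6-hydroxy-5,5-dimethyl-1-oxaspiro[2.5]octan-4-yl]methyl acetate
Product: 31 (1R,2S,4R)-2-(hydroxymethyl)-1,3,3-trimethylcyclohexane-1,4-diol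
Conditions: LiAlH4, THF, 0 °C to rt; Fieser work-up
Reagents that add atoms: none
Why: Hydride opens the spiro-oxirane at its unhindered CH2 terminus to the tertiary alcohol (axial methyl, equatorial hydroxyl) and cleaves the acetate in the same operation.

Step 22
Reactants: 31 (1R,2S,4R)-2-(hydroxymethyl)-1,3,3-trimethylcyclohexane-1,4-diol
Product: 32 (1R,3R,6R)-3,6-dihydroxy-2,2,6-trimethylcyclohexane-1-carbaldehyde
Conditions: TEMPO (10 mol%), PhI(OAc)2, CH2Cl2, rt; used directly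
Reagents that add atoms: none
Why: Oxoammonium oxidation is selective for the primary over the hindered secondary and the tertiary hydroxyl, and its near-neutral medium should avoid retro-aldol cleavage or dehydration of the β-hydroxy aldehyde.

Step 23
Reactants: 32 (1R,3R,6R)-3,6-dihydroxy-2,2,6-trimethylcyclohexane-1-carbaldehyde
Product: 33 (1R,2R,4R)-1,3,3-trimethyl-2-[(E)-2-(4,4,5,5-tetramethyl-1,3,2-dioxaborolan-2-yl)ethenyl]cyclohexane-1,4-diol
Conditions: Cl2CHBpin, CrCl2 (8 equiv), LiI, THF, rt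
Reagents that add atoms: 2-(dichloromethyl)-4,4,5,5-tetramethyl-1,3,2-dioxaborolane CC1(C)OB(C(Cl)Cl)OC1(C)C
Why: Takai–Utimoto chromium(II)-mediated boryl-olefination through a gem-dichromium species gives the (E)-alkenylboronate and tolerates free hydroxyls.

**Union and deprotection**

Step 24
Reactants: 26 (1S,2Z)-1-[(1S,2S,3R,6S)-3,6-bis[(TBS)oxy]-4-{[(TBS)oxy]methyl}-1,2-epoxycyclohex-4-en-1-yl]-3-iodobut-2-en-1-ol; 33 (1R,2R,4R)-1,3,3-trimethyl-2-[(E)-2-(4,4,5,5-tetramethyl-1,3,2-dioxaborolan-2-yl)ethenyl]cyclohexane-1,4-diol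
Product: 34 3-O,6-O,4-CH2O-tris(TBS) derivative of the target
Conditions: Pd(PPh3)4 (10 mol%), TlOEt, THF/H2O (3:1), rt
Reagents that add atoms: none
Why: Suzuki–Miyaura coupling with retention at both sp2 partners joins C3′ to C4′ and gives the (2′Z,4′E)-diene at room temperature, compatible with oxirane, silyl ethers and free hydroxyls.

Step 25
Reactants: 34 3-O,6-O,4-CH2O-tris(TBS) derivative of the target
Product: 35 target
Conditions: TBAF/AcOH (1:1), THF, 0 °C to rt
Reagents that add atoms: none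
Why: Fluoride cleaves the three silyl ethers, and acetic acid buffering keeps the oxirane-flanking hydroxyls protonated (no Payne rearrangement) without creating acidity that would ionise the dienylic C1′ alcohol.

**Compound list**

1 | but-2-yne-1,4-diol | OCC#CCO | starting material
2 | 4-[(4-methoxybenzyl)oxy]but-2-yn-1-ol | COc1ccc(COCC#CCO)cc1 | intermediate
3 | cyclic sodium alkenylaluminate from 2 (Al on C3, O–Al chelate) | [Na+].COCCO[Al-]1(OCCOC)OCC=C1COCc1ccc(OC)cc1 | intermediate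
4 | (2Z)-3-iodo-4-[(4-methoxybenzyl)oxy]but-2-en-1-ol | OC/C=C(\I)COCc1ccc(OC)cc1 | intermediate
5 | acrolein | C=CC=O | starting material
6 | dilithio alkoxide-alkenyllithium from 4 | [Li]OC/C=C(\[Li])COCc1ccc(OC)cc1 | intermediate
7 | rac-(4Z)-4-{[(4-methoxybenzyl)oxy]methyl}hexa-1,4-diene-3,6-diol | C=CC(O)/C(COCc1ccc(OC)cc1)=C\CO | intermediate
8 | rac-(4Z)-4-{[(4-methoxybenzyl)oxy]methyl}-6-[(triethylsilyl)oxy]hexa-1,4-dien-3-ol | C=CC(O)/C(COCc1ccc(OC)cc1)=C\CO[Si](CC)(CC)CC | intermediate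
9 | (3S,4Z)-4-{[(4-methoxybenzyl)oxy]methyl}-6-[(triethylsilyl)oxy]hexa-1,4-dien-3-ol | C=C[C@H](O)/C(COCc1ccc(OC)cc1)=C\CO[Si](CC)(CC)CC | intermediate
10 | methyl acrylate | C=CC(=O)OC | starting material
11 | methyl (2E,4S,5Z)-4-hydroxy-5-{[(4-methoxybenzyl)oxy]methyl}-7-[(triethylsilyl)oxy]hepta-2,5-dienoate | COC(=O)/C=C/[C@H](O)/C(COCc1ccc(OC)cc1)=C\CO[Si](CC)(CC)CC | intermediate
12 | methyl (2E,4S)-4-hydroxy-4-[(2R,3S)-2-{[(4-methoxybenzyl)oxy]methyl}-3-{[(triethylsilyl)oxy]methyl}oxiran-2-yl]but-2-enoate | COc1ccc(COC[C@@]2(O[C@H]2CO[Si](CC)(CC)CC)[C@@H](O)/C=C/C(=O)OC)cc1 | intermediate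
13 | methyl (2E,4S)-4-[(tert-butyldimethylsilyl)oxy]-4-[(2S,3S)-2-{[(4-methoxybenzyl)oxy]methyl}-3-{[(triethylsilyl)oxy]methyl}oxiran-2-yl]but-2-enoate | COc1ccc(COC[C@@]2(O[C@H]2CO[Si](CC)(CC)CC)[C@@H](O[Si](C)(C)C(C)(C)C)/C=C/C(=O)OC)cc1 | intermediate
14 | methyl (2E,4S)-4-[(tert-butyldimethylsilyl)oxy]-4-[(2S,3R)-3-formyl-2-{[(4-methoxybenzyl)oxy]methyl}oxiran-2-yl]but-2-enoate | COc1ccc(COC[C@@]2(O[C@H]2C=O)[C@@H](O[Si](C)(C)C(C)(C)C)/C=C/C(=O)OC)cc1 | intermediate
15 | C5-trimethylphosphonium ester enolate zwitterion of 14 | COc1ccc(COC[C@@]2(O[C@H]2C=O)[C@@H](O[Si](C)(C)C(C)(C)C)C([P+](C)(C)C)C=C([O-])OC)cc1 | intermediate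
16 | cyclised C5-phosphonium C3-alkoxide zwitterion | COc1ccc(COC[C@]23O[C@H]2[C@H]([O-])C(C(=O)OC)C([P+](C)(C)C)[C@@H]3O[Si](C)(C)C(C)(C)C)cc1 | intermediate
17 | methyl (1S,2S,3R,6S)-6-[(TBS)oxy]-1,2-epoxy-3-hydroxy-1-{[(4-methoxybenzyl)oxy]methyl}cyclohex-4-ene-4-carboxylate | COc1ccc(COC[C@]23O[C@H]2[C@H](O)C(C(=O)OC)=C[C@@H]3O[Si](C)(C)C(C)(C)C)cc1 | intermediate
18 | (1S,2S,3R,6S)-6-[(TBS)oxy]-1,2-epoxy-4-(hydroxymethyl)-1-{[(4-methoxybenzyl)oxy]methyl}cyclohex-4-en-3-ol | COc1ccc(COC[C@]23O[C@H]2[C@H](O)C(CO)=C[C@@H]3O[Si](C)(C)C(C)(C)C)cc1 | intermediate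
19 | (1S,2S,3R,6S)-3,6-bis[(TBS)oxy]-4-{[(TBS)oxy]methyl}-1,2-epoxy-1-{[(4-methoxybenzyl)oxy]methyl}cyclohex-4-ene | COc1ccc(COC[C@]23O[C@H]2[C@H](O[Si](C)(C)C(C)(C)C)C(CO[Si](C)(C)C(C)(C)C)=C[C@@H]3O[Si](C)(C)C(C)(C)C)cc1 | intermediate
20 | [(1S,2S,3R,6S)-3,6-bis[(TBS)oxy]-4-{[(TBS)oxy]methyl}-1,2-epoxycyclohex-4-en-1-yl]methanol | OC[C@]12O[C@H]1[C@H](O[Si](C)(C)C(C)(C)C)C(CO[Si](C)(C)C(C)(C)C)=C[C@@H]2O[Si](C)(C)C(C)(C)C | intermediate
21 | (1S,2S,3R,6S)-3,6-bis[(TBS)oxy]-4-{[(TBS)oxy]methyl}-1,2-epoxycyclohex-4-ene-1-carbaldehyde | O=C[C@]12O[C@H]1[C@H](O[Si](C)(C)C(C)(C)C)C(CO[Si](C)(C)C(C)(C)C)=C[C@@H]2O[Si](C)(C)C(C)(C)C | intermediate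
22 | propyne | CC#C | starting material
23 | (1Z)-1,2-bis(trimethylstannyl)prop-1-ene | CC(=C/[Sn](C)(C)C)/[Sn](C)(C)C | intermediate
24 | (Z)-2-(trimethylstannyl)prop-1-enyllithium | CC(=C/[Li])/[Sn](C)(C)C | intermediate
25 | (1S,2Z)-1-[(1S,2S,3R,6S)-3,6-bis[(TBS)oxy]-4-{[(TBS)oxy]methyl}-1,2-epoxycyclohex-4-en-1-yl]-3-(trimethylstannyl)but-2-en-1-ol | CC(=C/[C@H](O)[C@]12O[C@H]1[C@H](O[Si](C)(C)C(C)(C)C)C(CO[Si](C)(C)C(C)(C)C)=C[C@@H]2O[Si](C)(C)C(C)(C)C)/[Sn](C)(C)C | intermediate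
26 | (1S,2Z)-1-[(1S,2S,3R,6S)-3,6-bis[(TBS)oxy]-4-{[(TBS)oxy]methyl}-1,2-epoxycyclohex-4-en-1-yl]-3-iodobut-2-en-1-ol | CC(=C/[C@H](O)[C@]12O[C@H]1[C@H](O[Si](C)(C)C(C)(C)C)C(CO[Si](C)(C)C(C)(C)C)=C[C@@H]2O[Si](C)(C)C(C)(C)C)/I | intermediate
27 | (E)-geranyl acetate | CC(C)=CCC/C(C)=C/COC(C)=O | starting material
28 | (2E)-5-[(2R)-3,3-dimethyloxiran-2-yl]-3-methylpent-2-en-1-yl acetate | CC1(C)O[C@@H]1CC/C(C)=C/COC(C)=O | intermediate
29 | [(1S,3R)-3-hydroxy-2,2-dimethyl-6-methylidenecyclohexyl]methyl acetate | CC(=O)OC[C@@H]1C(C)(C)[C@H](O)CCC1=C | intermediate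
30 | [(3R,4S,6R)-6-hydroxy-5,5-dimethyl-1-oxaspiro[2.5]octan-4-yl]methyl acetate | CC(=O)OC[C@@H]1C(C)(C)[C@H](O)CC[C@@]12OC2 | intermediate
31 | (1R,2S,4R)-2-(hydroxymethyl)-1,3,3-trimethylcyclohexane-1,4-diol | OC[C@@H]1C(C)(C)[C@H](O)CC[C@@]1(C)O | intermediate
32 | (1R,3R,6R)-3,6-dihydroxy-2,2,6-trimethylcyclohexane-1-carbaldehyde | O=C[C@@H]1C(C)(C)[C@H](O)CC[C@@]1(C)O | intermediate
33 | (1R,2R,4R)-1,3,3-trimethyl-2-[(E)-2-(4,4,5,5-tetramethyl-1,3,2-dioxaborolan-2-yl)ethenyl]cyclohexane-1,4-diol | CC1(C)OB(/C=C/[C@@H]2C(C)(C)[C@H](O)CC[C@@]2(C)O)OC1(C)C | intermediate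
34 | 3-O,6-O,4-CH2O-tris(TBS) derivative of the target | CC(=C/[C@H](O)[C@]12O[C@H]1[C@H](O[Si](C)(C)C(C)(C)C)C(CO[Si](C)(C)C(C)(C)C)=C[C@@H]2O[Si](C)(C)C(C)(C)C)/C=C/[C@@H]1C(C)(C)[C@H](O)CC[C@@]1(C)O | intermediate
35 | target | CC(=C/[C@H](O)[C@]12O[C@H]1[C@H](O)C(CO)=C[C@@H]2O)/C=C/[C@@H]1C(C)(C)[C@H](O)CC[C@@]1(C)O | target

**Totals.** Total step count: 25. Longest linear sequence: 18 steps (steps 1–14, 16, 17, 24, 25).

**Steps most likely to fail**

Step 10 (key cyclisation). Phosphine addition to the γ-branched C5 may be too slow for turnover, or the C3 hydroxyl may form cis to the oxirane. The fallback sets out from 14 and replaces the catalytic process by a stoichiometric chalcogenide Michael–aldol sequence: lithium benzeneselenolate (THF, −78 °C) adds to C5 and the ester enolate closes onto the aldehyde to give the β-phenylselanyl aldol adduct F1. Oxidation (H2O2, pyridine, CH2Cl2, 0 °C) gives the selenoxide F2, whose syn-elimination toward the acidic C4–H, away from the oxygen-bearing C6, comes back to the route at 17.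

Step 16 (C1′ carbinol). Facial selectivity at the α-quaternary epoxy aldehyde may be poor, or partial chelation by the oxirane oxygen may reverse it, giving a mixture of C1′ epimers. The fallback sets out from 25 as its mixture with the C1′ epimer: Dess–Martin oxidation gives the (Z)-β-stannyl enone F3, and reagent-controlled reduction with (R)-Me-CBS and catecholborane (the quaternary C1 as large group) returns to 25.

Step 7 (directed epoxidation). Oxygen transfer to the alkene, which is deactivated by three allylic oxygens, may be slow and the threo preference may erode. The fallback sets out from 11 and moves control to the reagent: TBSOTf/2,6-lutidine gives the bis-silyl ether F4, PPTS in MeOH frees the primary allylic alcohol F5, and Sharpless epoxidation from that alcohol (Ti(OiPr)4, L-(+)-diisopropyl tartrate, TBHP, −20 °C) gives the epoxy alcohol F6. Dess–Martin oxidation of F6 comes back to the route at 14.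

Further compounds
F1 | step 10 | methyl (1S,2S,3R,6R)-6-[(TBS)oxy]-1,2-epoxy-3-hydroxy-1-{[(4-methoxybenzyl)oxy]methyl}-5-(phenylselanyl)cyclohexane-4-carboxylate (C4, C5 epimers) | COc1ccc(COC[C@]23O[C@H]2[C@H](O)C(C(=O)OC)C([Se]c4ccccc4)[C@@H]3O[Si](C)(C)C(C)(C)C)cc1
F2 | step 10 | selenoxide of F1 | COc1ccc(COC[C@]23O[C@H]2[C@H](O)C(C(=O)OC)C([Se](=O)c4ccccc4)[C@@H]3O[Si](C)(C)C(C)(C)C)cc1
F3 | step 16 | (2Z)-1-[(1S,2S,3R,6S)-3,6-bis[(TBS)oxy]-4-{[(TBS)oxy]methyl}-1,2-epoxycyclohex-4-en-1-yl]-3-(trimethylstannyl)but-2-en-1-one | CC(=C/C(=O)[C@]12O[C@H]1[C@H](O[Si](C)(C)C(C)(C)C)C(CO[Si](C)(C)C(C)(C)C)=C[C@@H]2O[Si](C)(C)C(C)(C)C)/[Sn](C)(C)C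
F4 | step 7 | methyl (2E,4S,5Z)-4-[(tert-butyldimethylsilyl)oxy]-5-{[(4-methoxybenzyl)oxy]methyl}-7-[(triethylsilyl)oxy]hepta-2,5-dienoate | COC(=O)/C=C/[C@H](O[Si](C)(C)C(C)(C)C)/C(COCc1ccc(OC)cc1)=C\CO[Si](CC)(CC)CC
F5 | step 7 | methyl (2E,4S,5Z)-4-[(tert-butyldimethylsilyl)oxy]-7-hydroxy-5-{[(4-methoxybenzyl)oxy]methyl}hepta-2,5-dienoate | COC(=O)/C=C/[C@H](O[Si](C)(C)C(C)(C)C)/C(COCc1ccc(OC)cc1)=C\CO
F6 | step 7 | methyl (2E,4S)-4-[(tert-butyldimethylsilyl)oxy]-4-[(2S,3S)-3-(hydroxymethyl)-2-{[(4-methoxybenzyl)oxy]methyl}oxiran-2-yl]but-2-enoate | COc1ccc(COC[C@@]2(O[C@H]2CO)[C@@H](O[Si](C)(C)C(C)(C)C)/C=C/C(=O)OC)cc1
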